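**Strategy.** The target is a mulberry-type Diels–Alder adduct whose aroyl ring at C4 of the methylcyclohexene carries a fused 2,2-dimethyl-2H-pyran (O1, C2, C3, C4, C4a, C8a). Everything rests on closing this pyran last from an aryl 1,1-dimethylpropargyl ether: on heating, a propargyl Claisen shift from O-4' to C-3', the carbon between the two ring oxygens that the 2'-OH···O=C chelate activates, a 1,5-hydrogen shift and an oxa-6π electrocyclisation forge C4a–C4 and O1–C2 in one operation. The precursor is the endo cyclohexene hexaacetate with the propargyl ether intact, made by a chiral borate-catalysed Diels–Alder reaction that sets all three stereocentres.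

Key step: step 14

Remark on locants: C1–C6 are the methylcyclohexene carbons (C1 methyl, C3 aryl, C4 aroyl, C5 2,4-dioxyphenyl). Primed locants belong to the aroyl ring on C4 (C-1' carries the carbonyl).

The VANOL borate in step 13 is used as whichever enantiomer directs the diene to the α-Si/β-Si face of the chelated enone.

Acetates are chosen as the final protecting groups because acid at the end would ketalise the C4 ketone with the flanking ortho-phenols; methoxymethyl groups are therefore exchanged for acetates at the chalcone stage.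

**Step 1**
Reactants: 1 2,4-dihydroxybenzaldehyde
Product: 2 2,4-bis(methoxymethoxy)benzaldehyde
Conditions: NaH, MOMCl, DMF, 0 °C to rt
Reagents that add atoms: chloromethyl methyl ether, COCCl
Why: Williamson-type O-alkylation of both phenoxides; NaH is used because the hydrogen-bonded 2-OH is sluggish under weaker bases.

**Step 2**
Reactants: 3 1-(2,4-dihydroxyphenyl)ethanone; 4 3-chloro-3-methylbut-1-yne
Product: 5 1-[2-hydroxy-4-(2-methylbut-3-yn-2-yloxy)phenyl]ethanone
Conditions: K2CO3, KI, CuI (cat.), acetone, reflux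
Reagents that add atoms: none
Why: copper-assisted O-propargylation of a phenol with a tertiary propargylic chloride; only the free 4-OH reacts because the 2-OH is locked in the hydrogen bond to the acetyl group.

**Step 3**
Reactants: 5 1-[2-hydroxy-4-(2-methylbut-3-yn-2-yloxy)phenyl]ethanone; 2 2,4-bis(methoxymethoxy)benzaldehyde
Product: 6 (E)-3-[2,4-bis(methoxymethoxy)phenyl]-1-[2-hydroxy-4-(2-methylbut-3-yn-2-yloxy)phenyl]prop-2-en-1-one
Conditions: KOH, EtOH/H2O, rt
Reagents that add atoms: none
Why: Claisen–Schmidt aldol condensation giving the thermodynamically favoured E-enone; the quaternary propargylic carbon cannot isomerise under base.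

**Step 4**
Reactants: 6 the bis(methoxymethyl) chalcone
Product: 7 (E)-3-(2,4-dihydroxyphenyl)-1-[2-hydroxy-4-(2-methylbut-3-yn-2-yloxy)phenyl]prop-2-en-1-one
Conditions: HCl (3 M aq), MeOH, 45 °C
Reagents that add atoms: none
Why: acid-catalysed methanolysis of the aryl methoxymethyl acetals through oxocarbenium ions should be much faster than ionisation of the tertiary propargyl aryl ether, whose cation is destabilised by the alkynyl group.

**Step 5**
Reactants: 7 the trihydroxy chalcone
Product: 8 (E)-4-{3-[2-hydroxy-4-(2-methylbut-3-yn-2-yloxy)phenyl]-3-oxoprop-1-enyl}-1,3-phenylene diacetate (dienophile)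
Conditions: Ac2O (2.1 equiv), Et3N, CH2Cl2, 0 °C
Reagents that add atoms: acetic anhydride, CC(=O)OC(C)=O
Why: selective O-acetylation of the two non-chelated phenols without acyl-transfer catalyst leaves the hydrogen-bonded 2'-OH free, as the later boron chelation requires.

**Step 6**
Reactants: 3 1-(2,4-dihydroxyphenyl)ethanone
Product: 9 1-(2,4-dihydroxy-3-iodophenyl)ethanone
Conditions: I2, HIO3, EtOH/H2O, rt
Reagents that add atoms: iodine, II; iodic acid, OI(=O)=O
Why: electrophilic aromatic iodination directed to C-3, the position ortho to both hydroxyl groups, with iodic acid reoxidising iodide so that all iodine is used; any 5-iodo isomer is removed by crystallisation.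

**Step 7**
Reactants: 9 1-(2,4-dihydroxy-3-iodophenyl)ethanone
Product: 10 1-[3-iodo-2,4-bis(methoxymethoxy)phenyl]ethanone
Conditions: NaH, MOMCl, DMF, 0 °C to rt
Reagents that add atoms: chloromethyl methyl ether, COCCl
Why: Williamson-type protection of both phenols, needed because a free 4-OH phenoxide would suppress enolate formation in the following aldol condensation.

**Step 8**
Reactants: 10 1-[3-iodo-2,4-bis(methoxymethoxy)phenyl]ethanone; 2 2,4-bis(methoxymethoxy)benzaldehyde
Product: 11 (E)-3-[2,4-bis(methoxymethoxy)phenyl]-1-[3-iodo-2,4-bis(methoxymethoxy)phenyl]prop-2-en-1-one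
Conditions: KOH, EtOH/H2O, rt
Reagents that add atoms: none
Why: Claisen–Schmidt aldol condensation to the E-chalcone; the aryl iodide and the acetals are inert to hydroxide.

**Step 9**
Reactants: 11 the tetrakis(methoxymethyl) iodochalcone
Product: 12 (E)-1-(2,4-dihydroxy-3-iodophenyl)-3-(2,4-dihydroxyphenyl)prop-2-en-1-one
Conditions: HCl (3 M aq), MeOH, 50 °C
Reagents that add atoms: none
Why: acid-catalysed acetal methanolysis, placed before the diene is introduced because an electron-rich aryl diene would not survive acid.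

**Step 10**
Reactants: 12 the tetrahydroxy iodochalcone
Product: 13 (E)-1-(2,4-diacetoxy-3-iodophenyl)-3-(2,4-diacetoxyphenyl)prop-2-en-1-one
Conditions: Ac2O (excess), pyridine, DMAP (cat.), CH2Cl2, rt
Reagents that add atoms: acetic anhydride, CC(=O)OC(C)=O
Why: exhaustive acetylation under nucleophilic catalysis also caps the hindered chelated 2'-OH, so that this chalcone cannot bind boron and compete as a dienophile later.

**Step 11**
Reactants: 14 2-methylbut-1-en-3-yne
Product: 15 (E)-4,4,5,5-tetramethyl-2-(3-methylbuta-1,3-dienyl)-1,3,2-dioxaborolane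
Conditions: pinacolborane, Cp2Zr(H)Cl (5 mol %), Et3N (cat.), neat, 60 °C
Reagents that add atoms: pinacolborane, CC1(C)OBOC1(C)C
Why: zirconium-catalysed syn-hydroboration of the terminal alkyne places boron on the terminal carbon and gives the E-alkenylboronate, leaving the 1,1-disubstituted alkene untouched.

**Step 12**
Reactants: 13 the tetraacetoxy iodochalcone; 15 the E-dienylboronate
Product: 16 (E)-1-[2,4-diacetoxy-3-((E)-3-methylbuta-1,3-dienyl)phenyl]-3-(2,4-diacetoxyphenyl)prop-2-en-1-one (diene)
Conditions: Pd(OAc)2 (5 mol %), SPhos (10 mol %), anhydrous K3PO4, toluene, 60 °C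
Reagents that add atoms: none
Why: Suzuki–Miyaura cross-coupling with retention of the E-alkene geometry; the bulky biaryl phosphine should allow coupling at the di-ortho-substituted iodide, and the anhydrous mild base should spare the aryl acetates.

**Step 13**
Reactants: 8 the 2'-hydroxychalcone dienophile; 16 the aryl diene
Product: 17 endo adduct (3S,4R,5S) hexaacetate carrying the 2-hydroxy-4-(2-methylbut-3-yn-2-yloxy)benzoyl group at C4
Conditions: B(OPh)3 (0.3 equiv), the appropriate enantiomer of VANOL (0.3 equiv), 4 Å MS, toluene, 25–40 °C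
Reagents that add atoms: none
Why: asymmetric Diels–Alder reaction of the boron-chelated 2'-hydroxychalcone, in which the E-enone fixes C4/C5 trans, the endo transition state places the C3 aryl cis to the C4 aroyl, the ortho/para orientation joins the aryl-bearing diene terminus to the α-carbon, and the vaulted biaryl ligand shields one face so that the diene adds to the α-Si/β-Si face to give (3S,4R,5S); the exo diastereomer is removed by chromatography.

**Step 14**
Reactants: 17 the endo adduct with the propargyl ether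
Product: 21 chromene hexaacetate (3S,4R,5S) with the 5-hydroxy-2,2-dimethyl-2H-chromene-6-carbonyl group at C4, via allenyl cyclohexadienone 18 (not isolated), via ortho-allenylphenol 19 (not isolated), via ortho-quinone methide 20 (not isolated)
Conditions: o-xylene (degassed), 140 °C, sealed tube, argon
Reagents that add atoms: none
Why: Heating the aryl 1,1-dimethylpropargyl ether triggers an aromatic propargyl Claisen [3,3]-sigmatropic shift from O-4' to C-3' giving dienone 18, which enolises to allenylphenol 19; a 1,5-hydrogen shift from the 4'-OH to the central allene carbon then gives the Z-configured ortho-quinone methide 20, and a thermal disrotatory oxa-6π electrocyclisation forms O1–C2. The closest known reaction type is the thermal conversion of 1,1-dimethylpropargyl ethers of 2-hydroxy-4-oxyaryl ketones into 5-hydroxy-2,2-dimethyl-2H-chromen-6-yl ketones. The only ring closed is the six-membered pyran, closed by the 6π electrocyclisation after the sigmatropic shift has made the C4a–C4 bond. No stereocentre is created, and C3, C4 and C5 of the cyclohexene should be untouched because the medium is neutral and base-free, the C4 hydrogen being the only epimerisable one. The step needs regioselectivity for C-3' over C-5' and chromene over 2-methylbenzofuran formation: the 2'-OH···O=C hydrogen bond fixes the ring so that the C3'–C4' bond has the higher double-bond character and C-3' is the doubly oxygen-activated ortho position, while the absence of base or fluoride disfavours the benzofuran pathway.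

**Step 15**
Reactants: 21 the chromene hexaacetate
Product: 22 the target CNP0115975.1
Conditions: K2CO3, MeOH, 0 °C to rt, argon; then aq NH4Cl
Reagents that add atoms: none
Why: base-mediated transesterification of the six aryl acetates with methanol; cold carbonate should neither epimerise C4 nor close the 2'-hydroxychalcone to a flavanone, the chromene is base-stable, and the absence of acid prevents ketalisation of the C4 ketone.

**Compound list**

1 | 2,4-dihydroxybenzaldehyde | O=Cc1ccc(O)cc1O | starting material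
2 | 2,4-bis(methoxymethoxy)benzaldehyde | COCOc1ccc(C=O)c(OCOC)c1 | intermediate
3 | 1-(2,4-dihydroxyphenyl)ethanone | CC(=O)c1ccc(O)cc1O | starting material
4 | 3-chloro-3-methylbut-1-yne | CC(C)(Cl)C#C | starting material
5 | 1-[2-hydroxy-4-(2-methylbut-3-yn-2-yloxy)phenyl]ethanone | CC(=O)c1ccc(OC(C)(C)C#C)cc1O | intermediate
6 | (E)-3-[2,4-bis(methoxymethoxy)phenyl]-1-[2-hydroxy-4-(2-methylbut-3-yn-2-yloxy)phenyl]prop-2-en-1-one | COCOc1ccc(/C=C/C(=O)c2ccc(OC(C)(C)C#C)cc2O)c(OCOC)c1 | intermediate
7 | (E)-3-(2,4-dihydroxyphenyl)-1-[2-hydroxy-4-(2-methylbut-3-yn-2-yloxy)phenyl]prop-2-en-1-one | Oc1ccc(/C=C/C(=O)c2ccc(OC(C)(C)C#C)cc2O)c(O)c1 | intermediate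
8 | (E)-4-{3-[2-hydroxy-4-(2-methylbut-3-yn-2-yloxy)phenyl]-3-oxoprop-1-enyl}-1,3-phenylene diacetate (dienophile) | CC(=O)Oc1ccc(/C=C/C(=O)c2ccc(OC(C)(C)C#C)cc2O)c(OC(C)=O)c1 | intermediate
9 | 1-(2,4-dihydroxy-3-iodophenyl)ethanone | CC(=O)c1ccc(O)c(I)c1O | intermediate
10 | 1-[3-iodo-2,4-bis(methoxymethoxy)phenyl]ethanone | CC(=O)c1ccc(OCOC)c(I)c1OCOC | intermediate
11 | (E)-3-[2,4-bis(methoxymethoxy)phenyl]-1-[3-iodo-2,4-bis(methoxymethoxy)phenyl]prop-2-en-1-one | COCOc1ccc(/C=C/C(=O)c2ccc(OCOC)c(I)c2OCOC)c(OCOC)c1 | intermediate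
12 | (E)-1-(2,4-dihydroxy-3-iodophenyl)-3-(2,4-dihydroxyphenyl)prop-2-en-1-one | Oc1ccc(/C=C/C(=O)c2ccc(O)c(I)c2O)c(O)c1 | intermediate
13 | (E)-1-(2,4-diacetoxy-3-iodophenyl)-3-(2,4-diacetoxyphenyl)prop-2-en-1-one | CC(=O)Oc1ccc(/C=C/C(=O)c2ccc(OC(C)=O)c(I)c2OC(C)=O)c(OC(C)=O)c1 | intermediate
14 | 2-methylbut-1-en-3-yne | CC(=C)C#C | starting material
15 | (E)-4,4,5,5-tetramethyl-2-(3-methylbuta-1,3-dienyl)-1,3,2-dioxaborolane | CC(=C)/C=C/B1OC(C)(C)C(C)(C)O1 | intermediate
16 | (E)-1-[2,4-diacetoxy-3-((E)-3-methylbuta-1,3-dienyl)phenyl]-3-(2,4-diacetoxyphenyl)prop-2-en-1-one (diene) | CC(=C)/C=C/c1c(OC(C)=O)ccc(C(=O)/C=C/c2ccc(OC(C)=O)cc2OC(C)=O)c1OC(C)=O | intermediate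
17 | endo Diels–Alder adduct (3S,4R,5S): 1-methylcyclohex-1-ene with 2,6-diacetoxy-3-[(E)-3-(2,4-diacetoxyphenyl)prop-2-enoyl]phenyl at C3, 2-hydroxy-4-(2-methylbut-3-yn-2-yloxy)benzoyl at C4 and 2,4-diacetoxyphenyl at C5; C3/C4 cis, C4/C5 trans | CC1=C[C@H](c2c(OC(C)=O)ccc(C(=O)/C=C/c3ccc(OC(C)=O)cc3OC(C)=O)c2OC(C)=O)[C@H](C(=O)c2ccc(OC(C)(C)C#C)cc2O)[C@@H](c2ccc(OC(C)=O)cc2OC(C)=O)C1 | intermediate
18 | allenyl cyclohexadienone (not isolated; as 17, but the C4 acyl group is 2-hydroxy-3-(3-methylbuta-1,2-dienyl)-4-oxocyclohexa-1,5-dien-1-ylcarbonyl, C-3' epimers) | CC1=C[C@H](c2c(OC(C)=O)ccc(C(=O)/C=C/c3ccc(OC(C)=O)cc3OC(C)=O)c2OC(C)=O)[C@H](C(=O)C2=C(O)C(C=C=C(C)C)C(=O)C=C2)[C@@H](c2ccc(OC(C)=O)cc2OC(C)=O)C1 | intermediate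
19 | ortho-allenylphenol (not isolated; as 17, but the C4 aroyl group is 2,4-dihydroxy-3-(3-methylbuta-1,2-dienyl)benzoyl) | CC1=C[C@H](c2c(OC(C)=O)ccc(C(=O)/C=C/c3ccc(OC(C)=O)cc3OC(C)=O)c2OC(C)=O)[C@H](C(=O)c2ccc(O)c(C=C=C(C)C)c2O)[C@@H](c2ccc(OC(C)=O)cc2OC(C)=O)C1 | intermediate
20 | ortho-quinone methide (not isolated; as 17, but the C4 acyl group is 2-hydroxy-3-(3-methylbut-2-enylidene)-4-oxocyclohexa-1,5-dien-1-ylcarbonyl, side chain syn to the C-4' carbonyl) | CC1=C[C@H](c2c(OC(C)=O)ccc(C(=O)/C=C/c3ccc(OC(C)=O)cc3OC(C)=O)c2OC(C)=O)[C@H](C(=O)C2=C(O)/C(=C/C=C(C)C)C(=O)C=C2)[C@@H](c2ccc(OC(C)=O)cc2OC(C)=O)C1 | intermediate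
21 | chromene hexaacetate (3S,4R,5S): as 17, but the C4 aroyl group is 5-hydroxy-2,2-dimethyl-2H-chromene-6-carbonyl | CC1=C[C@H](c2c(OC(C)=O)ccc(C(=O)/C=C/c3ccc(OC(C)=O)cc3OC(C)=O)c2OC(C)=O)[C@H](C(=O)c2ccc3c(c2O)C=CC(C)(C)O3)[C@@H](c2ccc(OC(C)=O)cc2OC(C)=O)C1 | intermediate
22 | CNP0115975.1, (3S,4R,5S) heptaphenol | CC1=C[C@H](c2c(O)ccc(C(=O)/C=C/c3ccc(O)cc3O)c2O)[C@H](C(=O)c2ccc3c(c2O)C=CC(C)(C)O3)[C@@H](c2ccc(O)cc2O)C1 | target

**Step count.** Total: 15 steps. Longest linear sequence: 9 steps (steps 6, 7, 8, 9, 10, 12, 13, 14, 15, from compound 3).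

**Steps most likely to fail**

1. Step 13 (Diels–Alder). What may go wrong is insufficient facial or endo/exo discrimination, or stalling of catalyst turnover because the product stays bound to boron. Fallback: starting from 8 and 16, the cycloaddition is run as an electron-transfer process on Ag nanoparticles supported on SiO2 (zerovalent silver, CH2Cl2, 50 °C). This method is known for 2'-hydroxychalcones and favours endo adducts, but gives the racemate. The endo racemate, that is 17 together with its mirror image ent-17 F1, is resolved by preparative HPLC on a chiral stationary phase, and the route is rejoined at 17.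

2. Step 14 (key cascade). What may go wrong is thermal damage before the cascade is complete: epimerisation at C4, acetyl scrambling onto the liberated phenol, or diversion of the allenyl intermediate. Fallback: starting from 17, the terminal alkyne is semihydrogenated (H2, Pd/CaCO3 poisoned with Pb(OAc)2, quinoline, EtOAc) to the 1,1-dimethylallyl ether F2. Its aromatic Claisen rearrangement proceeds at a much lower temperature (toluene, about 110 °C) and should give the 3'-prenyl-2',4'-dihydroxy compound F3. A biomimetic oxidative cyclisation with DDQ in benzene (hydride abstraction to the ortho-quinone methide, then oxa-6π closure onto the non-chelated 4'-oxygen) rejoins the route at 21.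

3. Step 12 (Suzuki–Miyaura coupling). What may go wrong is cleavage of the aryl acetates by the base, or slow coupling at the di-ortho-substituted iodide with competing protodeboronation or polymerisation of the dienylboronate. Fallback: starting from 13, a Heck reaction with 2-methylbut-3-en-2-ol (Pd(OAc)2, Bu4NCl, NaHCO3, DMF, 60 °C) should give the tertiary allylic alcohol F4. Syn-dehydration with methyl N-(triethylammoniosulfonyl)carbamate (Burgess reagent; toluene, 50 °C), which can only remove a methyl hydrogen, rejoins the route at 16.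

**Further compounds**

F1 | step 13 | ent-17, the (3R,4S,5R) mirror image of adduct 17 | CC1=C[C@@H](c2c(OC(C)=O)ccc(C(=O)/C=C/c3ccc(OC(C)=O)cc3OC(C)=O)c2OC(C)=O)[C@@H](C(=O)c2ccc(OC(C)(C)C#C)cc2O)[C@H](c2ccc(OC(C)=O)cc2OC(C)=O)C1
F2 | step 14 | 1,1-dimethylallyl ether: as 17, but the C4 aroyl group is 2-hydroxy-4-(2-methylbut-3-en-2-yloxy)benzoyl | CC1=C[C@H](c2c(OC(C)=O)ccc(C(=O)/C=C/c3ccc(OC(C)=O)cc3OC(C)=O)c2OC(C)=O)[C@H](C(=O)c2ccc(OC(C)(C)C=C)cc2O)[C@@H](c2ccc(OC(C)=O)cc2OC(C)=O)C1
F3 | step 14 | 3'-prenyl phenol: as 17, but the C4 aroyl group is 2,4-dihydroxy-3-(3-methylbut-2-enyl)benzoyl | CC1=C[C@H](c2c(OC(C)=O)ccc(C(=O)/C=C/c3ccc(OC(C)=O)cc3OC(C)=O)c2OC(C)=O)[C@H](C(=O)c2ccc(O)c(CC=C(C)C)c2O)[C@@H](c2ccc(OC(C)=O)cc2OC(C)=O)C1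
F4 | step 12 | (E)-1-[2,4-diacetoxy-3-((E)-3-hydroxy-3-methylbut-1-enyl)phenyl]-3-(2,4-diacetoxyphenyl)prop-2-en-1-one | CC(C)(O)/C=C/c1c(OC(C)=O)ccc(C(=O)/C=C/c2ccc(OC(C)=O)cc2OC(C)=O)c1OC(C)=O
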